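**Strategy**

- **Cuts:** First the two aryl C3–CH2 bonds at the central methylene are cut, giving two copies of one monomer plus formaldehyde. In the monomer the ring bond C1–C2 is cut, between the butyryl-bearing carbon and its hydroxyl-bearing neighbour. In the opened chain the C1–C(=O)Pr bond and the C3–C4 bond are cut.
- **Forward:** A four-carbon enol-ether acid is extended with a malonate half-ester to a tert-butyl β-keto ester, which is butyrylated at its terminal methyl. The chain is closed thermally through an acylketene to the benzene ring. This ring is made once, and two copies are joined through one formaldehyde carbon.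
- **Enabling feature:** Each benzene ring carries its only OCH3 on C6, between butyryl-bearing C1 and methyl-bearing C5. Carried as the enol ether C5=C6 of an open chain, this unit holds C1 and the C4 acyl arm on the same side of one double bond. It also acidifies the C1 methylene and caps the one oxygen that could lactonise onto C2, so the ketene carbon C2 is reached by C1 alone.
- **Stereochemistry:** The target has no stereocentre. Only the E geometry of the enol ether matters; it is set with the acid and can correct itself by tautomerisation before ring closure.

Key step: step 5

Remark: the ring numbering (C1 butyryl, C2 OH, C3 H or CH2 bridge, C4 OH, C5 CH3, C6 OCH3) is also used for the open-chain precursors, while locants inside systematic names are the usual ones. The enol ether is assumed to form mainly as the E isomer, and any Z isomer should converge at the dianion and thermolysis stages.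

Step 1
Reactants: 1 methyl 2-methylacetoacetate
Product: 3 methyl (E)-3-methoxy-2-methylbut-2-enoate, via dimethyl ketal 2 (not isolated)
Conditions: HC(OMe)3 (1.5 equiv), conc. H2SO4 (cat.), neat, 25 to 60 °C; then fractional distillation
Reagents that add atoms: trimethyl orthoformate, COC(OC)OC
Why: Acid-catalysed ketalisation by the orthoester followed by loss of methanol from ketal 2 is the standard enol etherification of β-keto esters, and under these equilibrating conditions the E isomer (OCH3 anti to the ester) should predominate.

Step 2
Reactants: 3 methyl (E)-3-methoxy-2-methylbut-2-enoate
Product: 4 (E)-3-methoxy-2-methylbut-2-enoic acid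
Conditions: KOH (2 equiv), MeOH–H2O, reflux; then 1 M HCl, 0 °C, to pH 3, rapid extraction, recrystallisation
Reagents that add atoms: potassium hydroxide, [K+].[OH-]
Why: This is an ordinary ester saponification in which the vinylogous-carbonate enol ether is inert to hydroxide and tolerates a brief cold acidification, and crystallisation of the acid should raise its E purity.

Step 3
Reactants: 4 (E)-3-methoxy-2-methylbut-2-enoic acid; 5 mono-tert-butyl malonate
Product: 8 tert-butyl (E)-5-methoxy-4-methyl-3-oxohex-4-enoate, via acyl imidazolide 6 (not isolated), via magnesium malonate enolate 7 (not isolated)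
Conditions: 4, 1,1'-carbonyldiimidazole (1.1 equiv), THF, 25 °C; separately 5 (1.5 equiv), iPrMgCl (3.0 equiv), THF, 0 to 25 °C; combine, 25 to 45 °C; aq. NH4Cl
Reagents that add atoms: none
Why: In this Masamune–Brooks decarboxylative Claisen acylation the magnesium-bound malonate enolate is C-acylated by the imidazolide and loses CO2, which forms the C3–C4 bond under near-neutral conditions that spare the enol ether and the tert-butyl ester.

Step 4
Reactants: 8 tert-butyl (E)-5-methoxy-4-methyl-3-oxohex-4-enoate; 9 N-methoxy-N-methylbutanamide
Product: 12 tert-butyl (E)-5-methoxy-4-methyl-3,7-dioxodec-4-enoate, via dilithio dianion 10 (not isolated), via tetrahedral adduct 11 (not isolated)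
Conditions: LiN(iPr)2 (commercial solution, 2.3 equiv), THF, −78 to −30 °C; 9 (1.1 equiv), −78 to −20 °C; AcOH in THF, −78 °C, then pH 6 phosphate buffer; short filtration through neutral silica
Reagents that add atoms: none
Why: This is the vinylogous form of the β-keto ester dianion acylation, in which the C3 methylene is enolised first, the second equivalent of base removes a proton from the methyl group syn to the carbonyl (the γ-deprotonation known for 3-alkoxy enoates and enones), the terminal carbanion adds to the Weinreb amide, and the chelated adduct 11 withholds the acidic product until the cold quench.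

Step 5
Reactants: 12 tert-butyl (E)-5-methoxy-4-methyl-3,7-dioxodec-4-enoate
Product: 16 1-(4,6-dihydroxy-2-methoxy-3-methylphenyl)butan-1-one, via acylketene 13 (not isolated), via hydroxy dienylketene 14 (not isolated), via cyclohexadienone 15 (not isolated)
Conditions: 12 added by syringe pump to refluxing toluene (final 0.005 M, 111 °C), argon, slow distillative removal of tBuOH, no acid or base
Reagents that add atoms: none
Why: Proposed new method: heating makes the enolised tert-butyl β-keto ester 12 lose tert-butanol to give acylketene 13, the known thermal behaviour of such esters, and a prototropic shift (relayed by the released alcohol and by the phenol as it forms) from the doubly activated C1 methylene to the C4 carbonyl oxygen gives hydroxy dienylketene 14, of which only the isomer with C3 and C6 cis on C4=C5 can close while the other returns through 13. The C1–C2 bond then forms by a disrotatory six-electron electrocyclisation (in polar terms a C-acylation of the enol carbon C1 by the ketene), which closes the only new ring, the six-membered carbocycle, with the ketene C=C inside and its C=O outside that ring. Dienone 15 enolises at once to arene 16, so its single sp3 centre is lost, no stereocentre has to be controlled and the closure is irreversible. The closest known reaction types are the dienylketene-to-phenol closure that ends the Danheiser benzannulation and the base-mediated Claisen cyclisation of 3,5,7-trioxo esters to acylphloroglucinols, whereas the carbocyclisation of a thermally generated acylketene onto a chain that carries the enol ether has not been shown. The step needs C-acylation at C1 to win over lactonisation to a 2-pyranone, over aldol closure of C3 onto the butyryl carbonyl and over bimolecular capture of the ketene. The methyl group on the C6 oxygen removes the only oxygen nucleophile within six-ring reach, the absence of acid and base leaves the ketene as by far the strongest electrophile, slow addition at high dilution disfavours dimerisation and O-acylation of 16, and rotation about C5–C6 in 14 lets any Z isomer of 12 converge.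

Step 6
Reactants: 16 1-(4,6-dihydroxy-2-methoxy-3-methylphenyl)butan-1-one (two equivalents); 17 formaldehyde
Product: 20 pseudoaspidin, via hydroxymethyl phenol 18 (not isolated), via ortho-quinone methide 19 (not isolated)
Conditions: 37% aq. HCHO (0.5 equiv), 1% aq. KOH (2.2 equiv per 16), MeOH–H2O, argon, 0 to 25 °C; then 1 M HCl
Reagents that add atoms: none
Why: Lederer–Manasse hydroxymethylation of the phenolate at C3, loss of hydroxide to quinone methide 19 and conjugate capture by a second phenolate is the standard construction of methylene-bridged acylphloroglucinols, and the single open ring position together with half an equivalent of formaldehyde should leave the symmetric dimer as the only coupling product.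

**Compound list**

1 | methyl 2-methylacetoacetate | COC(=O)C(C)C(C)=O | starting material
2 | methyl 3,3-dimethoxy-2-methylbutanoate (racemic) | COC(=O)C(C)C(C)(OC)OC | intermediate (not isolated)
3 | methyl (E)-3-methoxy-2-methylbut-2-enoate | C/C(OC)=C(/C)C(=O)OC | intermediate
4 | (E)-3-methoxy-2-methylbut-2-enoic acid | C/C(OC)=C(/C)C(=O)O | intermediate
5 | mono-tert-butyl malonate | CC(C)(C)OC(=O)CC(=O)O | starting material
6 | (E)-1-(1H-imidazol-1-yl)-3-methoxy-2-methylbut-2-en-1-one | C/C(OC)=C(/C)C(=O)n1ccnc1 | intermediate (not isolated)
7 | magnesium enolate-carboxylate of mono-tert-butyl malonate | [Mg+2].[O-]C(=O)C=C([O-])OC(C)(C)C | intermediate (not isolated)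
8 | tert-butyl (E)-5-methoxy-4-methyl-3-oxohex-4-enoate | C/C(OC)=C(/C)C(=O)CC(=O)OC(C)(C)C | intermediate
9 | N-methoxy-N-methylbutanamide | CCCC(=O)N(C)OC | starting material
10 | dilithio dianion of 8 (ester enolate plus terminal dienolate) | [Li+].[Li+].C=C(OC)C(C)=C([O-])C=C([O-])OC(C)(C)C | intermediate (not isolated)
11 | dilithium salt of the tetrahedral adduct of 10 and 9 (racemic at the carbinolamine carbon) | [Li+].[Li+].CCCC([O-])(N(C)OC)C/C(OC)=C(/C)C([O-])=CC(=O)OC(C)(C)C | intermediate (not isolated)
12 | tert-butyl (E)-5-methoxy-4-methyl-3,7-dioxodec-4-enoate | CCCC(=O)C/C(OC)=C(/C)C(=O)CC(=O)OC(C)(C)C | intermediate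
13 | (E)-5-methoxy-4-methyldeca-1,4-diene-1,3,7-trione (acylketene) | CCCC(=O)C/C(OC)=C(/C)C(=O)C=C=O | intermediate (not isolated)
14 | (3E)-3-hydroxy-5-methoxy-4-methyldeca-1,3,5-triene-1,7-dione (hydroxy dienylketene) | O=C=C/C(O)=C(/C)C(OC)=CC(=O)CCC | intermediate (not isolated)
15 | 6-butanoyl-3-hydroxy-5-methoxy-4-methylcyclohexa-2,4-dien-1-one (racemic, transient) | CCCC(=O)C1C(=O)C=C(O)C(C)=C1OC | intermediate (not isolated)
16 | 1-(4,6-dihydroxy-2-methoxy-3-methylphenyl)butan-1-one | CCCC(=O)c1c(O)cc(O)c(C)c1OC | intermediate
17 | formaldehyde | C=O | starting material
18 | 1-[4,6-dihydroxy-5-(hydroxymethyl)-2-methoxy-3-methylphenyl]butan-1-one | CCCC(=O)c1c(O)c(CO)c(O)c(C)c1OC | intermediate (not isolated)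
19 | 4-butanoyl-5-hydroxy-3-methoxy-2-methyl-6-methylidenecyclohexa-2,4-dien-1-one | C=C1C(=O)C(C)=C(OC)C(C(=O)CCC)=C1O | intermediate (not isolated)
20 | pseudoaspidin, bis(3-butanoyl-2,6-dihydroxy-4-methoxy-5-methylphenyl)methane | CCCC(=O)c1c(O)c(Cc2c(O)c(C)c(OC)c(C(=O)CCC)c2O)c(O)c(C)c1OC | target

Total step count: 6
Longest linear sequence: 6 steps (1, 3, 4, 8, 12, 16, 20)

**Steps most likely to fail**

**Step 5.** The ketene may be drained by processes faster than the C1–C2 closure. Slow tautomerisation of the C1 methylene would leave time for dimerisation, for O-acylation of phenol already formed, or for aldol condensation between C3 and the butyryl carbonyl of unreacted chain.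

The fallback uses known chemistry, sets out from 12 and comes back at 16. The ketene is intercepted on purpose by heating 12 with excess methanol in toluene at 110 °C in a sealed vessel, the usual thermal ester exchange of tert-butyl β-keto esters. This should give methyl (E)-5-methoxy-4-methyl-3,7-dioxodec-4-enoate F1. The ester is then closed anionically with excess NaOMe in MeOH at reflux, with Mg(OMe)2 as the chelating alternative. This is the Claisen (Dieckmann-type) cyclisation established for 3,5,7-trioxo esters. The C1 carbanion displaces methoxide at C2 while the butyryl ketone is shielded as its enolate, and any methoxide exchange at C6 is degenerate. Acidification should give 16.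

**Step 4.** The delocalised terminal carbanion may add too slowly to the amide carbonyl, so that proton transfer from the α-methylene of the amide or attack through C5 takes over.

The fallback sets out from 8 and comes back at 12. Dianion 10 is generated as before but intercepted at −78 °C with butanal, the class of electrophile for which terminal attack of 3-alkoxy dienolates is best documented. This should give racemic tert-butyl (E)-7-hydroxy-5-methoxy-4-methyl-3-oxodec-4-enoate F2. Oxidation of the secondary alcohol with Dess–Martin periodinane (1.1 equiv, NaHCO3, CH2Cl2, 0 °C) should then give 12.

**Step 3.** The imidazolide of a tetrasubstituted vinylogous carbonate is a weak and hindered acyl donor, so C-acylation may stall while the malonate simply decarboxylates.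

The fallback sets out from 4 and comes back at 8. Acid 4 is converted under neutral conditions with 1-chloro-N,N,2-trimethylprop-1-en-1-amine (CH2Cl2, 0 °C) into (E)-3-methoxy-2-methylbut-2-enoyl chloride F3. This chloride is added to the lithium enolate of tert-butyl acetate (2.2 equiv, made with LiN(iPr)2, THF, −78 °C) in a crossed Claisen condensation. The second equivalent of enolate deprotonates the product, and a mild acidic work-up should release 8.

**Further compounds**

F1 | step 5 | methyl (E)-5-methoxy-4-methyl-3,7-dioxodec-4-enoate | CCCC(=O)C/C(OC)=C(/C)C(=O)CC(=O)OC
F2 | step 4 | tert-butyl (E)-7-hydroxy-5-methoxy-4-methyl-3-oxodec-4-enoate (racemic) | CCCC(O)C/C(OC)=C(/C)C(=O)CC(=O)OC(C)(C)C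
F3 | step 3 | (E)-3-methoxy-2-methylbut-2-enoyl chloride | C/C(OC)=C(/C)C(=O)Cl
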